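**Retrosynthetic overview**

- Target 12 is cut at both aryl–C(=O) bonds (Friedel–Crafts acylation of resorcinol) to give all-trans 2,4-diphenylcyclobutane-1,3-dicarboxylic acid 10.
- 10 comes from the all-cis bis(quinolin-8-yl amide) 7 by N-Boc activation, methanolysis and epimerisation at C1 and C3, which moves both carbonyls to the face opposite the phenyls.
- 7 comes from cis-cyclobutane-1,3-bis(quinolin-8-yl amide) 4 and two iodobenzenes: the C2–Ph and C4–Ph bonds are made by twofold amide-directed Pd-catalysed methylene C–H arylation.
- Feature used: in the cyclobutane, the phenyl-bearing C2 and C4 each sit between the carbonyl-bearing C1 and C3, so each ring CH2 of a cis-1,3-dicarbonyl cyclobutane is β to both carbonyls and has a C–H on the carbonyl face.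
- The four-membered ring is bought preformed as cis-cyclobutane-1,3-dicarboxylic acid 1; no ring is formed in the route.

Key step: step 3

Remark: the target has mirror planes through C1/C3 and through C2/C4 and is achiral. Its stereodescriptors therefore fix only the relative configuration (aroyls 1,3-cis, phenyls 2,4-cis, every vicinal pair trans), and no absolute stereocontrol is needed.

**Route**

Step 1
Reactants: 1 cis-cyclobutane-1,3-dicarboxylic acid
Product: 2 cis-cyclobutane-1,3-dicarbonyl dichloride
Conditions: (COCl)2 (2.5 equiv), cat. DMF, CH2Cl2, 0 °C to rt; evaporate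
Reagents that add atoms: oxalyl chloride, ClC(=O)C(=O)Cl
Why: Acid chloride formation with oxalyl chloride and catalytic DMF (Vilsmeier-type activation) runs without base at or below room temperature, so the α-carbons are not enolised and the cis-1,3 relationship should be kept.

Step 2
Reactants: 2 cis-cyclobutane-1,3-dicarbonyl dichloride; 3 quinolin-8-amine (2.2 equiv)
Product: 4 cis-N1,N3-di(quinolin-8-yl)cyclobutane-1,3-dicarboxamide
Conditions: pyridine (3 equiv), cat. DMAP, CH2Cl2, 0 °C to rt; slow addition of 2 to the amine
Reagents that add atoms: none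
Why: N-Acylation of the weakly nucleophilic 8-aminoquinoline by an acid chloride (Schotten–Baumann-type amidation) is the standard way to install this directing group, pyridine as a mild base limits ketene formation so the cis configuration should carry through, and adding 2 to excess amine disfavours intramolecular imide closure.

Step 3
Reactants: 4 cis-N1,N3-di(quinolin-8-yl)cyclobutane-1,3-dicarboxamide; 5 iodobenzene (8 equiv)
Product: 7 all-cis-2,4-diphenyl-N1,N3-di(quinolin-8-yl)cyclobutane-1,3-dicarboxamide, via all-cis 2-phenyl diamide 6 (not isolated)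
Conditions: Pd(OAc)2 (20 mol%), AgOAc (4.4 equiv), PivOH (30 mol%), toluene, 110 °C, sealed tube
Reagents that add atoms: none
Why: Each deprotonated amide nitrogen and its quinoline nitrogen bind Pd(II) as an N,N-chelate, carboxylate-assisted concerted metalation–deprotonation of the ring methylene C–H cis to that amide gives a five-membered palladacycle, and oxidative addition of iodobenzene to Pd(IV) followed by C–C reductive elimination delivers phenyl with retention while AgOAc removes iodide and returns Pd(II). The closest known reaction is the Pd(II)/Pd(IV) aminoquinoline-directed β-C(sp3)–H arylation of cyclobutanecarboxamides, including twofold methylene arylation to all-cis products. No ring is closed. The new stereocentres C2 and C4 are set by the substrate: a palladacycle can form only on the ring face that carries the cis amides, so each phenyl should arrive cis to both amides and the two phenyls are thereby cis to each other. The step needs face selectivity, complete twofold arylation and no α-epimerisation; the first is secured by the cis-fused metallacycle geometry, the second is helped because C2 and C4 are equivalent and each is β to both carbonyls so that either amide can direct either event (excess iodobenzene and silver salt driving the slower, more congested second arylation of 6), and the third by the weakly basic carboxylate medium.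

Step 4
Reactants: 7 all-cis-2,4-diphenyl-N1,N3-di(quinolin-8-yl)cyclobutane-1,3-dicarboxamide
Product: 8 all-cis-N1,N3-bis(tert-butoxycarbonyl)-2,4-diphenyl-N1,N3-di(quinolin-8-yl)cyclobutane-1,3-dicarboxamide
Conditions: Boc2O (8 equiv), DMAP (2 equiv), MeCN, 60 °C
Reagents that add atoms: di-tert-butyl dicarbonate, CC(C)(C)OC(=O)OC(=O)OC(C)(C)C
Why: DMAP-catalysed N-tert-butoxycarbonylation of the secondary anilides (Grieco-type amide activation) should give twisted N-acyl carbamates whose acyl carbons are electrophilic and whose aminoquinoline unit is a leaving group, without touching any ring stereocentre.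

Step 5
Reactants: 8 all-cis-N1,N3-bis(tert-butoxycarbonyl)-2,4-diphenyl-N1,N3-di(quinolin-8-yl)cyclobutane-1,3-dicarboxamide
Product: 9 dimethyl (1α,2β,3α,4β)-2,4-diphenylcyclobutane-1,3-dicarboxylate (all-trans)
Conditions: NaOMe (6 equiv), MeOH/THF, 0 °C to 60 °C; aq. NH4Cl
Reagents that add atoms: sodium methoxide (in methanol), C[O-].[Na+]
Why: Methanolysis of the N-Boc-activated amides (addition–elimination at the acyl carbon or E1cB through a ketene, both ending in the methyl ester) is followed in the same pot by methoxide-mediated enolisation at C1 and C3 (base-mediated epimerisation), which should drain the all-cis array into the all-trans isomer with all four substituents pseudo-equatorial, while the non-acidic phenyl-bearing C2 and C4 keep their mutual cis relationship.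

Step 6
Reactants: 9 dimethyl (1α,2β,3α,4β)-2,4-diphenylcyclobutane-1,3-dicarboxylate
Product: 10 (1α,2β,3α,4β)-2,4-diphenylcyclobutane-1,3-dicarboxylic acid (all-trans)
Conditions: LiOH·H2O (6 equiv), THF/MeOH/H2O, 50 °C; then 1 M HCl
Reagents that add atoms: lithium hydroxide, [Li+].[OH-]
Why: Saponification (BAc2 ester hydrolysis) of two unhindered pseudo-equatorial methyl esters should be clean, and because the all-trans configuration is already the thermodynamic one the basic medium cannot erode it.

Step 7
Reactants: 10 (1α,2β,3α,4β)-2,4-diphenylcyclobutane-1,3-dicarboxylic acid; 11 resorcinol (5 equiv)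
Product: 12 [(1α,2β,3α,4β)-2,4-diphenylcyclobutane-1,3-diyl]bis[(2,4-dihydroxyphenyl)methanone]
Conditions: BF3·OEt2 (neat, excess), 85 °C; then aq. NaOAc
Reagents that add atoms: none
Why: Friedel–Crafts C-acylation of resorcinol by a carboxylic acid in BF3·OEt2 (Nencki/Houben–Hoesch-type deoxybenzoin synthesis, known for α-branched acids) should place each acyl group at C4 of resorcinol, para to one hydroxyl and ortho to the other, with any aryl ester formed first converging on the same ketone by Fries rearrangement, and the trans disposition of each carboxyl to both neighbouring phenyls disfavours intramolecular indanone formation.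

**Compound list**

1 | cis-cyclobutane-1,3-dicarboxylic acid | OC(=O)[C@H]1C[C@@H](C(=O)O)C1 | starting material
2 | cis-cyclobutane-1,3-dicarbonyl dichloride | ClC(=O)[C@H]1C[C@@H](C(=O)Cl)C1 | intermediate
3 | quinolin-8-amine | Nc1cccc2cccnc12 | starting material
4 | cis-N1,N3-di(quinolin-8-yl)cyclobutane-1,3-dicarboxamide | O=C(Nc1cccc2cccnc12)[C@H]1C[C@@H](C(=O)Nc2cccc3cccnc23)C1 | intermediate
5 | iodobenzene | Ic1ccccc1 | starting material
6 | all-cis-2-phenyl-N1,N3-di(quinolin-8-yl)cyclobutane-1,3-dicarboxamide (phenyl cis to both amides) | O=C(Nc1cccc2cccnc12)[C@H]1C[C@@H](C(=O)Nc2cccc3cccnc23)[C@H]1c1ccccc1 | intermediate (not isolated)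
7 | all-cis-2,4-diphenyl-N1,N3-di(quinolin-8-yl)cyclobutane-1,3-dicarboxamide | O=C(Nc1cccc2cccnc12)[C@H]1[C@@H](c2ccccc2)[C@@H](C(=O)Nc2cccc3cccnc23)[C@H]1c1ccccc1 | intermediate
8 | all-cis-N1,N3-bis(tert-butoxycarbonyl)-2,4-diphenyl-N1,N3-di(quinolin-8-yl)cyclobutane-1,3-dicarboxamide | O=C(N(C(=O)OC(C)(C)C)c1cccc2cccnc12)[C@H]1[C@@H](c2ccccc2)[C@@H](C(=O)N(C(=O)OC(C)(C)C)c2cccc3cccnc23)[C@H]1c1ccccc1 | intermediate
9 | dimethyl (1α,2β,3α,4β)-2,4-diphenylcyclobutane-1,3-dicarboxylate (esters cis to each other, phenyls cis to each other, vicinal pairs trans) | COC(=O)[C@H]1[C@H](c2ccccc2)[C@@H](C(=O)OC)[C@@H]1c1ccccc1 | intermediate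
10 | (1α,2β,3α,4β)-2,4-diphenylcyclobutane-1,3-dicarboxylic acid (all-trans) | OC(=O)[C@H]1[C@H](c2ccccc2)[C@@H](C(=O)O)[C@@H]1c1ccccc1 | intermediate
11 | resorcinol | Oc1cccc(O)c1 | starting material
12 | [(1α,2β,3α,4β)-2,4-diphenylcyclobutane-1,3-diyl]bis[(2,4-dihydroxyphenyl)methanone] | O=C(c1ccc(O)cc1O)[C@H]1[C@H](c2ccccc2)[C@@H](C(=O)c2ccc(O)cc2O)[C@@H]1c1ccccc1 | target

**Step count**

Total steps: 7. Longest linear sequence: 7 (from 1).

**Steps most likely to fail**

Step 3. The two bidentate aminoquinoline amides may sequester palladium, with the second chelate occupying the sites needed for oxidative addition, or the reaction may stall after the first arylation because the all-cis ring is congested. The fallback uses a single directing group and sets out from 1. Dehydration with Ac2O at reflux should give the bicyclic anhydride 3-oxabicyclo[3.1.1]heptane-2,4-dione F1. Opening it with quinolin-8-amine 3 in toluene at 80 °C should give cis-3-(quinolin-8-ylcarbamoyl)cyclobutane-1-carboxylic acid F2. Methylation with MeI and K2CO3 in DMF should give methyl cis-3-(quinolin-8-ylcarbamoyl)cyclobutane-1-carboxylate F3. The known twofold aminoquinoline-directed methylene arylation of a cyclobutanecarboxamide with iodobenzene 5 (Pd(OAc)2, AgOAc, toluene, 110 °C) should then give methyl all-cis-2,4-diphenyl-3-(quinolin-8-ylcarbamoyl)cyclobutane-1-carboxylate F4. Boc2O and DMAP in MeCN should give its N-Boc derivative, methyl all-cis-3-[tert-butoxycarbonyl(quinolin-8-yl)carbamoyl]-2,4-diphenylcyclobutane-1-carboxylate F5. NaOMe in MeOH at 60 °C should cleave the activated amide and epimerise C1 and C3, so that the route is rejoined at 9.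

Step 7. The second acylation of the hindered diacid may remain incomplete, or the hot Lewis acid may cleave the cyclobutane. The fallback sets out from 10 and uses a preformed acid chloride and a protected arene. Oxalyl chloride with catalytic DMF in CH2Cl2 should give (1α,2β,3α,4β)-2,4-diphenylcyclobutane-1,3-dicarbonyl dichloride F6. Friedel–Crafts acylation of 1,3-dimethoxybenzene with AlCl3 in CH2Cl2 at 0 °C should give [(1α,2β,3α,4β)-2,4-diphenylcyclobutane-1,3-diyl]bis[(2,4-dimethoxyphenyl)methanone] F7. Demethylation with BBr3 in CH2Cl2 from −78 °C to rt should return to the route at 12.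

Step 5. Methoxide may attack the carbamate carbonyl instead of the hindered acyl carbon; the Boc group is then lost and the inert anilide returns, or the freed amide anion closes onto the neighbouring acyl group as a bicyclic imide. The fallback sets out from 8 and separates cleavage from epimerisation. LiOH and H2O2 in THF/H2O at 0 °C (hydroperoxide as a small α-nucleophile) should give all-cis-2,4-diphenylcyclobutane-1,3-dicarboxylic acid F8 without epimerisation. TMSCHN2 in MeOH/toluene should give dimethyl all-cis-2,4-diphenylcyclobutane-1,3-dicarboxylate F9. NaOMe in MeOH at 60 °C should then epimerise C1 and C3 of this ester and rejoin the route at 9.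

**Further compounds**

F1 | step 3 | 3-oxabicyclo[3.1.1]heptane-2,4-dione | O=C1OC(=O)[C@H]2C[C@@H]1C2
F2 | step 3 | cis-3-(quinolin-8-ylcarbamoyl)cyclobutane-1-carboxylic acid | OC(=O)[C@H]1C[C@@H](C(=O)Nc2cccc3cccnc23)C1
F3 | step 3 | methyl cis-3-(quinolin-8-ylcarbamoyl)cyclobutane-1-carboxylate | COC(=O)[C@H]1C[C@@H](C(=O)Nc2cccc3cccnc23)C1
F4 | step 3 | methyl all-cis-2,4-diphenyl-3-(quinolin-8-ylcarbamoyl)cyclobutane-1-carboxylate | COC(=O)[C@H]1[C@@H](c2ccccc2)[C@@H](C(=O)Nc2cccc3cccnc23)[C@H]1c1ccccc1
F5 | step 3 | methyl all-cis-3-[tert-butoxycarbonyl(quinolin-8-yl)carbamoyl]-2,4-diphenylcyclobutane-1-carboxylate | COC(=O)[C@H]1[C@@H](c2ccccc2)[C@@H](C(=O)N(C(=O)OC(C)(C)C)c2cccc3cccnc23)[C@H]1c1ccccc1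
F6 | step 7 | (1α,2β,3α,4β)-2,4-diphenylcyclobutane-1,3-dicarbonyl dichloride | ClC(=O)[C@H]1[C@H](c2ccccc2)[C@@H](C(=O)Cl)[C@@H]1c1ccccc1
F7 | step 7 | [(1α,2β,3α,4β)-2,4-diphenylcyclobutane-1,3-diyl]bis[(2,4-dimethoxyphenyl)methanone] | O=C(c1ccc(OC)cc1OC)[C@H]1[C@H](c2ccccc2)[C@@H](C(=O)c2ccc(OC)cc2OC)[C@@H]1c1ccccc1
F8 | step 5 | all-cis-2,4-diphenylcyclobutane-1,3-dicarboxylic acid | OC(=O)[C@H]1[C@@H](c2ccccc2)[C@@H](C(=O)O)[C@H]1c1ccccc1
F9 | step 5 | dimethyl all-cis-2,4-diphenylcyclobutane-1,3-dicarboxylate | COC(=O)[C@H]1[C@@H](c2ccccc2)[C@@H](C(=O)OC)[C@H]1c1ccccc1
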